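The earlier runs and the new flask were computed with constants of no real substance, noise included.

A small charge of second end groups, less than the first end groups beside it, goes into the flask, which is the larch run carried on to 15 d.

| flask | first end groups | second end groups | remark | time |
|---|---|---|---|---|
| larch | 0.80 M | 0.72 M | the very flask that is asked about, followed so far |  |
| birch | 0.80 M | 1.4 M | run made earlier |  |
| flask | 0.80 M | 0.720 M |  | 15 d |

- larch (time / d: links / %): 0.500: 10.6; 1.67: 10.2; 2.50: 10.3; 4.00: 8.6; 6.00: 8.3; 8.00: 8.9
- birch (time / d: links / %): 1.04: 21.9; 3.00: 19.7; 5.00: 21.4; 8.00: 20.6; 12.0: 21.7; 15.0: 22.2

(readings scatter by 1 percentage point)

- why nothing more happens at 15 d, or that something still does (it is still moving / the second end groups has run out first / all of the first end groups has reacted / forward and back rates have come level)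
- links at 15 d, in percent of the first end groups charged

- the reaction counts as stopped when no species that holds the first end groups changes by six tenths of a point or more over the second half of the time

1. The larch links lie flat from 0.500 d on, with a mean of 9.48%. The birch mean is 21.3%.

2. A balance of one first and one second end group against links would need one constant in both runs. Larch gives 0.163 /M and birch gives a larger 0.219 /M. This reckoning therefore reads the larch stop as the 0.72 M of second end groups being used up, which makes them the limiting reagent, with unseen paths taking what the links do not hold.

3. Larch then stands at 10.5%: the link yield on second end groups, the links standing per second end group charged.

4. Multiplied by the charge ratio, this yield gives 9.48% of the first end groups for the flask at 15 d.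

5. The weak link is the yield itself. Birch reads 12.1%, higher than larch, so the yield is carried only at the same second charge, and the flask has that charge.

The forecast gives 9.3%, range 8.3% to 10.3%, and the end "forward and back rates have come level", parting from this reckoning on the end: “I therefore trust the flask's own plateau, shaded slightly down for the possible dip”.

    first end groups + second end groups → links (k = 0.0957 /M/h)
    first end groups + second end groups → rings, rate k2*[first end groups] as long as [second end groups] is above zero (k = 0.133 /h)
    links ⇌ isomer of the product (K = 0.700, k = 0.0583 /h)
    2 second end groups → self-condensation product (k = 0.0245 /M/h)

The flask gives 9.35%, inside the forecast's range, and the end is "the second end groups has run out first", with 0% of the second charge left at 15.0 d. The yield of 10.5% had given 9.48% here. In the neighbour flask, the same recipe with 2.0 M of first end groups, the same second charge and the same yield give 3.79% of the first end groups. The computed result is 3.98%, with 0% of the second end groups left.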